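## Analysis of the target

The target 16 is a cyclohex-3-ene in which four adjacent ring carbons, C6, C1, C2 and C3, carry phenyl, the ring A aroyl group (a 2,6-dihydroxy-3,4-dimethoxyphenyl ketone), prenyl and methyl; C3=C4 is the ring alkene and C5 the only methylene. C1, C2 and C6 are stereocentres, all S: the aroyl group on C1 is trans to both the C6 phenyl and the C2 prenyl group, so phenyl and prenyl are cis to each other across C1. Sensitive points are the C1–H bond α to the ketone, two trisubstituted alkenes that do not tolerate strong protic or Lewis acid, and the electron-rich, doubly chelated resorcinol unit. Two things make the synthesis hard. The ketone carbonyl lies between a ring carbon flanked by two substituted carbons and an aryl carbon flanked by two oxygens, so this bond is difficult to form late. The all-trans arrangement around C1 is also not what an endo [4+2] union of a chalcone with a 1-substituted diene delivers. The strategy rests on three facts: C1 is α to the aryl ketone, C6 is benzylic and two bonds from C4, and C3 carries a methyl group next to C4. With a carbonyl at C4, C1–C6 is a Michael bond to a styryl ethyl ketone and C2=C3 is an aldol-condensation bond to a formyl carbon at C2, that is, a Robinson annulation with the aryl ketone in place from the start. The C4 oxygen of the resulting enone then serves as the handle through which C6 controls C2.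

## Retrosynthetic reasoning

Ring carbons keep the numbering of 16 (C1 aroyl, C2 prenyl, C3 methyl, C6 phenyl) in all intermediates.

16 ⇒ 15. The two phenolic O–H bonds are masked as methoxymethyl ethers. Free phenols cannot be carried: in formyl ketone 7 they would close onto the formyl carbon to a chromone, and they would quench aryllithium 5. The acetals also direct the lithiation that makes 5 and are the only protecting groups of the route. The forward step must remove them with acid mild enough for two trisubstituted alkenes.

15 ⇒ 14. The side-chain C=C bond of the prenyl group is cut, leaving aldehyde 14 with a CH2–CHO arm on C2. The cut is made there because such an arm next to a ring alkene is the product pattern of a Claisen rearrangement. The forward olefination must take the aldehyde and leave the hindered aryl ketone alone.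

14 ⇒ 13. The C2–CH2 bond is cut and the C4–O bond restored, giving allyl vinyl ether 13. The sigmatropic shift moves carbon from the C4 oxygen to C2 on one face of the ring, creates the C3=C4 alkene and removes the C4 oxygen in the same event, so the configuration at C2 follows from that at C4. Direct conjugate addition of an allyl nucleophile to C2 of enone 11 was set aside for two reasons. C2 would have to be attacked anti to the C1 aroyl group but syn to the C6 phenyl group, against the axial approach that a 5-substituted cyclohexenone prefers, so the two controlling groups oppose each other. The organometallic reagent would also meet an acidic C1–H and a second ketone.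

13 ⇒ 12 ⇒ 11. The O–vinyl bond and then the C4–H bond are cut, leading through alcohol 12 to enone 11. What is gained is that C4 can be set from C6: axial hydride delivery to the half-chair of 11 should give the alcohol cis to phenyl, and the shift copies this relationship to C2 (phenyl and prenyl cis in 16). The forward reduction must touch the enone carbonyl only.

11 ⇒ 7 + 8. The C1–C6 bond and the C2=C3 double bond are cut. This opens the carbocycle into formyl ketone 7 and enone 8, two pieces of similar size. The cut is made here because C1 is the carbon between the two carbonyls of 7 and C6 is the β-carbon of 8, while C3 and its methyl are the ethyl group of 8. The forward reaction must add 7 to one face of 8 (C6), close the ring onto the formyl carbon rather than the aryl ketone, lose water, and let C1 settle trans to phenyl.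

7 ⇒ 6. The bond between the methyl carbon of 6 and the formyl carbon is cut (crossed Claisen condensation with a formate ester). Only 6 can enolise, so the condensation is unambiguous.

6 ⇒ 5 ⇒ 4. The aryl–acyl bond is cut to aryllithium 5 and an acetyl donor that stops at the ketone stage. The position between the two acetal oxygens of 4 is the one a lithium base removes, so the crowded ketone is made early and by the arene's own directing groups.

4 ⇒ 3 ⇒ 2 ⇒ 1. The acetals are removed to diol 3, whose second hydroxyl comes from the formyl group of commercial aldehyde 1 by aryl migration to oxygen (via formate 2). The substitution pattern of ring A is thus bought, not built.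

## Alternatives that were turned down

Ring A positions are written C1′ (carbonyl-bearing) to C6′.

Alternative 1: The carbocycle is kept and the C1–acyl carbon bond and the C2–CH2 bond are cut. This leads to (S)-4-phenylcyclohex-2-en-1-one A2, tris(methylthio)methyllithium A3 as a masked carboxyl anion, and 1-bromo-3-methylbut-2-ene A4. In the forward key step A3 adds to the β-carbon of A2 anti to the neighbouring phenyl group, and the enolate is alkylated by A4 anti to the new substituent. The product is (2S,3R,4S)-2-(3-methylbut-2-en-1-yl)-4-phenyl-3-[tris(methylsulfanyl)methyl]cyclohexan-1-one A1.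
- For it: each new centre is set by the substituent directly beside it, a matched and well-understood case. On the configuration of C2 this is stronger than the chosen route, which relays the information from C6 through C4.
- Against it: A2 must first be made as a single enantiomer. The ketone of A1 must be converted into the C3 methyl alkene (enol triflate towards C4, then methyl coupling). Most seriously, the orthothioester must be unmasked to an acyl derivative that a 2,6-dioxygenated aryl metal then attacks at a carbon flanked by two substituted ring carbons. The most hindered bond of the molecule is left to the end, where enolisation at C1 and failure to add compete.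
- Comparison: the sequence is not shorter once A2 and the ring A nucleophile are counted. In place of the stronger C2 control, the chosen strategy has the aryl ketone in place from the third step and builds the ring with two stereocentres in one catalytic operation.

Alternative 2: Ring A is disconnected so that C1′ and C2′ come from an alkyne and the other four carbons from a cyclobutenone. The partners are 2,3-dimethoxycyclobut-2-en-1-one A6 and the silyloxyalkyne A7, which is tert-butyldimethylsilyl-protected 1-[(1S,2S,6S)-3-methyl-2-(3-methylbut-2-en-1-yl)-6-phenylcyclohex-3-en-1-yl]-3-(triisopropylsilyloxy)prop-2-yn-1-ol. On heating, A6 opens to a vinylketene, which adds the alkyne in a [2+2] sense. The four-membered ring opens again and a 6π closure with tautomerisation gives the phenol A5, with free hydroxyl on C6′, silyloxy on C2′ and the silylated carbinol on C1′.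
- For it: no bond is made by attack on a hindered carbonyl, and the substitution pattern of ring A follows from the mechanism. On the aryl–C1 linkage this is stronger than the chosen route, whose lithiation rests on a preference between two directing groups.
- Against it: all three ring stereocentres and both alkenes must already be present in A7, so a complete stereocontrolled synthesis of the carbocycle is still needed and the key step does nothing for the stereochemical problem. A6 is not commercial and costs several steps. Ketene intermediates are generated hot in the presence of two alkenes. A5 is an ortho-hydroxybenzyl silyl ether, prone to ortho-quinone methide formation, and must still be desilylated and oxidised at a crowded benzylic carbinol.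
- Comparison: it is the longest of the four. The chosen strategy instead forms the carbocycle and its first two stereocentres in the same step.

Alternative 3: The aryl–carbonyl bond is cut to (1S,2S,6S)-3-methyl-2-(3-methylbut-2-en-1-yl)-6-phenylcyclohex-3-ene-1-carboxylic acid A9 and the aryne precursor 3,4,5-trimethoxy-2-(trimethylsilyl)phenyl trifluoromethanesulfonate A10. Fluoride releases the aryne from A10. The carboxylate of A9 adds through oxygen to the aryne carbon remote from the methoxy group (C6′), and the aryl anion formed beside the methoxy group attacks the acyl carbon. The four-membered intermediate opens to (6-hydroxy-2,3,4-trimethoxyphenyl)[(1S,2S,6S)-3-methyl-2-(3-methylbut-2-en-1-yl)-6-phenylcyclohex-3-en-1-yl]methanone A8. Cleavage of the C2′ methyl ether would then give 16.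
- For it: ring A needs no protecting groups, the ketone arises by an intramolecular acyl shift, and the endgame is the shortest. On protecting-group economy it is stronger than the chosen route.
- Against it: A9 with its trans,trans arrangement is itself the unsolved stereochemical problem. The acyl shift must occur at a carboxyl carbon between two substituted ring carbons, where O-arylation without migration and protonation of the aryl anion compete. The final demethylation must distinguish the C2′ methoxy from its neighbour on C3′ while the carbonyl is already chelated by the C6′ hydroxyl, and it needs a Lewis acid in the presence of the prenyl and ring alkenes.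
- Comparison: the chosen strategy pays with two acetals, but sets the stereocentres and places the ketone in the same sequence, and ends with a mild protic deprotection.

Key step: step 5

## Route

Assumption: the sense of induction of the 9-amino-9-deoxy-epi-cinchona amines is taken to follow their additions of cyclic 1,3-dicarbonyl donors to benzylideneacetone, which points to the quinidine-derived amine for S at C6; the quinine-derived pseudoenantiomer would be used if the sense proved opposite.

Step 1
Reactants: 1 3-hydroxy-4,5-dimethoxybenzaldehyde
Product: 3 4,5-dimethoxybenzene-1,3-diol, via 3-hydroxy-4,5-dimethoxyphenyl formate 2 (not isolated)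
Conditions: mCPBA, CH2Cl2, 0 °C → rt; NaHCO3 wash; then K2CO3 (cat.), MeOH, rt
Reagents that add atoms: 3-chloroperoxybenzoic acid (mCPBA), OOC(=O)c1cccc(Cl)c1
Why: Baeyer–Villiger oxidation: in the peracid adduct the electron-rich aryl group (methoxy para to the formyl carbon) migrates in preference to hydrogen, and formate 2 is cleaved by methanolysis; the same conversion of trialkoxybenzaldehydes into phenols is routine.

Step 2
Reactants: 3 4,5-dimethoxybenzene-1,3-diol
Product: 4 1,2-dimethoxy-3,5-bis(methoxymethoxy)benzene
Conditions: MOMCl, i-Pr2NEt, CH2Cl2, 0 °C → rt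
Reagents that add atoms: chloromethyl methyl ether (MOMCl), COCCl
Why: Twofold O-alkylation of the phenols (Williamson-type ether synthesis with a reactive α-chloro ether); the acetals withstand the organolithium, hydride, ylide and heat that follow and are cleaved by mild acid at the end.

Step 3
Reactants: 4 1,2-dimethoxy-3,5-bis(methoxymethoxy)benzene
Product: 6 1-[2,6-bis(methoxymethoxy)-3,4-dimethoxyphenyl]ethan-1-one, via [2,6-bis(methoxymethoxy)-3,4-dimethoxyphenyl]lithium 5 (not isolated)
Conditions: n-BuLi, THF, 0 °C; then MeC(O)N(OMe)Me, −78 → 0 °C; NH4Cl (aq.)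
Reagents that add atoms: N-methoxy-N-methylacetamide, CC(=O)N(C)OC
Why: Directed ortho-metalation: the ring hydrogen between the two methoxymethoxy groups is flanked by the two strongest lithium-coordinating groups and should be removed in preference to the one between a methoxymethoxy and a methoxy group. Aryllithium 5 adds to the N-methoxy-N-methyl amide to a chelated tetrahedral adduct that releases ketone 6 only on work-up, so no second addition occurs.

Step 4
Reactants: 6 1-[2,6-bis(methoxymethoxy)-3,4-dimethoxyphenyl]ethan-1-one
Product: 7 3-[2,6-bis(methoxymethoxy)-3,4-dimethoxyphenyl]-3-oxopropanal (chelated hydroxymethylene enol form)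
Conditions: NaH, HCO2Et, THF, 0 °C → rt; then AcOH/H2O, 0 °C
Reagents that add atoms: ethyl formate, CCOC=O
Why: Crossed Claisen condensation: only 6 can enolise and only the formate can act as acceptor, and the product is drawn out of the equilibrium as its stabilised sodium enolate. 7 is liberated as the hydroxymethylene ketone and used at once, because aroylacetaldehydes condense with themselves on standing.

Step 5
Reactants: 7 3-[2,6-bis(methoxymethoxy)-3,4-dimethoxyphenyl]-3-oxopropanal; 8 (E)-1-phenylpent-1-en-3-one
Product: 11 (4S,5S)-4-[2,6-bis(methoxymethoxy)-3,4-dimethoxybenzoyl]-2-methyl-5-phenylcyclohex-2-en-1-one, via Michael adduct 9 (not isolated), via aldol 10 (not isolated)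
Conditions: 9-amino-9-deoxy-epi-quinidine (20 mol%), salicylic acid (40 mol%), 8 (1.5 equiv), PhMe, rt, slow addition of 7; then 45 °C
Reagents that add atoms: none
Why: Proposed new method: the primary amine condenses with enone 8 to an iminium ion whose protonated quinuclidine, paired with salicylate, covers one face; the hydroxymethylene enol of 7 adds through C1 to the open Re face of the β-carbon, which forms C1–C6 and fixes C6 as S. The closest known reaction type is the 9-amino-9-deoxy-epi-cinchona-catalysed Michael addition of β-keto esters and cyclic 1,3-diketones to benzylideneacetone-type enones with ensuing aldol condensation; new here are a 3-aryl-3-oxopropanal as donor and ring closure onto its formyl carbon. The addition leaves the enamine of the ethyl ketone in 9, whose C3 attacks the formyl carbon C2 in a 6-(enolendo)-exo-trig aldol closure to 10, and E1cB loss of water gives the C2=C3 enone of 11. C6 is set by the catalyst; C1, which is α to the aryl ketone and γ to the new enone, equilibrates through its enol under the amine salt to the diequatorial trans arrangement with phenyl. The step needs the formyl group and not the aryl ketone as aldol acceptor, which the higher electrophilicity of the aldehyde and the two ortho methoxymethoxy groups that twist and shield the aryl ketone secure. It also needs the amine to activate 8 instead of being tied up by the formyl group of 7 as a vinylogous amide; slow addition of 7 to 8 and catalyst, and the acid that keeps this condensation reversible, serve this. The acetals tolerate the weak carboxylic acid.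

Step 6
Reactants: 11 (4S,5S)-4-[2,6-bis(methoxymethoxy)-3,4-dimethoxybenzoyl]-2-methyl-5-phenylcyclohex-2-en-1-one
Product: 12 [2,6-bis(methoxymethoxy)-3,4-dimethoxyphenyl][(1S,4R,6S)-4-hydroxy-3-methyl-6-phenylcyclohex-2-en-1-yl]methanone (hydroxyl cis to phenyl)
Conditions: NaBH4, CeCl3·7H2O, MeOH, −78 °C
Reagents that add atoms: none
Why: Luche 1,2-reduction: the cerium-activated enone carbonyl is reduced at −78 °C while the aryl ketone, twisted between two ortho substituents and α-branched, should not react. Axial hydride delivery to the half-chair with aroyl and phenyl equatorial gives the pseudoequatorial C4 alcohol cis to the C6 phenyl (4R), as with 5-substituted 2-methylcyclohexenones such as carvone.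

Step 7
Reactants: 12 [2,6-bis(methoxymethoxy)-3,4-dimethoxyphenyl][(1S,4R,6S)-4-hydroxy-3-methyl-6-phenylcyclohex-2-en-1-yl]methanone
Product: 13 [2,6-bis(methoxymethoxy)-3,4-dimethoxyphenyl][(1S,4R,6S)-4-(ethenyloxy)-3-methyl-6-phenylcyclohex-2-en-1-yl]methanone
Conditions: butyl vinyl ether (solvent), Pd(OCOCF3)2 (5 mol%), 4,7-diphenyl-1,10-phenanthroline (5 mol%), Et3N (10 mol%), 75 °C
Reagents that add atoms: butyl vinyl ether, C=COCCCC
Why: Palladium-catalysed transfer vinylation (transetherification) of a secondary allylic alcohol; the C4–O bond is not broken, so C4 keeps its configuration, and triethylamine keeps the medium safe for the acetals.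

Step 8
Reactants: 13 [2,6-bis(methoxymethoxy)-3,4-dimethoxyphenyl][(1S,4R,6S)-4-(ethenyloxy)-3-methyl-6-phenylcyclohex-2-en-1-yl]methanone
Product: 14 2-[(1S,5S,6S)-6-[2,6-bis(methoxymethoxy)-3,4-dimethoxybenzoyl]-2-methyl-5-phenylcyclohex-2-en-1-yl]acetaldehyde (side chain trans to aroyl, cis to phenyl)
Conditions: PhMe, i-Pr2NEt (5 mol%), sealed tube, 180 °C
Reagents that add atoms: none
Why: Claisen [3,3]-sigmatropic rearrangement: the new C–C bond forms at C2 on the ring face from which the oxygen leaves C4 (suprafacial 1,3-transfer), so the acetaldehyde arm enters cis to phenyl and trans to aroyl (2S in the numbering of 16) and the alkene is placed at C3=C4. The conditions are thermal and neutral, which the C1 centre and the acetals tolerate.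

Step 9
Reactants: 14 2-[(1S,5S,6S)-6-[2,6-bis(methoxymethoxy)-3,4-dimethoxybenzoyl]-2-methyl-5-phenylcyclohex-2-en-1-yl]acetaldehyde
Product: 15 [2,6-bis(methoxymethoxy)-3,4-dimethoxyphenyl][(1S,2S,6S)-3-methyl-2-(3-methylbut-2-en-1-yl)-6-phenylcyclohex-3-en-1-yl]methanone
Conditions: i-PrPPh3I, n-BuLi, THF, 0 °C; then 14, −78 °C → rt
Reagents that add atoms: isopropyltriphenylphosphonium iodide, CC(C)[P+](c1ccccc1)(c1ccccc1)c1ccccc1.[I-]
Why: Wittig olefination with the non-stabilised isopropylidene ylide converts the aldehyde into the prenyl alkene; the di-ortho-substituted, α-branched aryl ketone is too hindered to compete at low temperature.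

Step 10
Reactants: 15 [2,6-bis(methoxymethoxy)-3,4-dimethoxyphenyl][(1S,2S,6S)-3-methyl-2-(3-methylbut-2-en-1-yl)-6-phenylcyclohex-3-en-1-yl]methanone
Product: 16 (2,6-dihydroxy-3,4-dimethoxyphenyl)[(1S,2S,6S)-3-methyl-2-(3-methylbut-2-en-1-yl)-6-phenylcyclohex-3-en-1-yl]methanone
Conditions: HCl (3 M aq.), MeOH, 40 °C
Reagents that add atoms: none
Why: Acid-catalysed acetal exchange with methanol removes both methoxymethyl groups, each assisted by the neighbouring ketone oxygen. The dilute acid should leave the two trisubstituted alkenes alone, and C1, trans to both neighbours, has no driving force to epimerise to the all-cis isomer.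

## Compound list

1 | 3-hydroxy-4,5-dimethoxybenzaldehyde | O=Cc1cc(O)c(OC)c(OC)c1 | starting material
2 | 3-hydroxy-4,5-dimethoxyphenyl formate | O=COc1cc(O)c(OC)c(OC)c1 | intermediate (not isolated)
3 | 4,5-dimethoxybenzene-1,3-diol | Oc1cc(O)c(OC)c(OC)c1 | intermediate
4 | 1,2-dimethoxy-3,5-bis(methoxymethoxy)benzene | COCOc1cc(OC)c(OC)c(OCOC)c1 | intermediate
5 | [2,6-bis(methoxymethoxy)-3,4-dimethoxyphenyl]lithium | COCOc1cc(OC)c(OC)c(OCOC)c1[Li] | intermediate (not isolated)
6 | 1-[2,6-bis(methoxymethoxy)-3,4-dimethoxyphenyl]ethan-1-one | COCOc1cc(OC)c(OC)c(OCOC)c1C(C)=O | intermediate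
7 | 3-[2,6-bis(methoxymethoxy)-3,4-dimethoxyphenyl]-3-oxopropanal | COCOc1cc(OC)c(OC)c(OCOC)c1C(=O)CC=O | intermediate
8 | (E)-1-phenylpent-1-en-3-one | CCC(=O)/C=C/c1ccccc1 | starting material
9 | (3S)-2-[2,6-bis(methoxymethoxy)-3,4-dimethoxybenzoyl]-5-oxo-3-phenylheptanal (C2 epimers and enol) | COCOc1cc(OC)c(OC)c(OCOC)c1C(=O)C(C=O)[C@H](CC(=O)CC)c1ccccc1 | intermediate (not isolated)
10 | (5S)-4-[2,6-bis(methoxymethoxy)-3,4-dimethoxybenzoyl]-3-hydroxy-2-methyl-5-phenylcyclohexan-1-one (mixture at C2, C3, C4) | COCOc1cc(OC)c(OC)c(OCOC)c1C(=O)C1C(O)C(C)C(=O)C[C@@H]1c1ccccc1 | intermediate (not isolated)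
11 | (4S,5S)-4-[2,6-bis(methoxymethoxy)-3,4-dimethoxybenzoyl]-2-methyl-5-phenylcyclohex-2-en-1-one | COCOc1cc(OC)c(OC)c(OCOC)c1C(=O)[C@H]1C=C(C)C(=O)C[C@@H]1c1ccccc1 | intermediate
12 | [2,6-bis(methoxymethoxy)-3,4-dimethoxyphenyl][(1S,4R,6S)-4-hydroxy-3-methyl-6-phenylcyclohex-2-en-1-yl]methanone | COCOc1cc(OC)c(OC)c(OCOC)c1C(=O)[C@H]1C=C(C)[C@H](O)C[C@@H]1c1ccccc1 | intermediate
13 | [2,6-bis(methoxymethoxy)-3,4-dimethoxyphenyl][(1S,4R,6S)-4-(ethenyloxy)-3-methyl-6-phenylcyclohex-2-en-1-yl]methanone | COCOc1cc(OC)c(OC)c(OCOC)c1C(=O)[C@H]1C=C(C)[C@H](OC=C)C[C@@H]1c1ccccc1 | intermediate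
14 | 2-[(1S,5S,6S)-6-[2,6-bis(methoxymethoxy)-3,4-dimethoxybenzoyl]-2-methyl-5-phenylcyclohex-2-en-1-yl]acetaldehyde | COCOc1cc(OC)c(OC)c(OCOC)c1C(=O)[C@H]1[C@H](CC=O)C(C)=CC[C@@H]1c1ccccc1 | intermediate
15 | [2,6-bis(methoxymethoxy)-3,4-dimethoxyphenyl][(1S,2S,6S)-3-methyl-2-(3-methylbut-2-en-1-yl)-6-phenylcyclohex-3-en-1-yl]methanone | COCOc1cc(OC)c(OC)c(OCOC)c1C(=O)[C@H]1[C@H](CC=C(C)C)C(C)=CC[C@@H]1c1ccccc1 | intermediate
16 | (2,6-dihydroxy-3,4-dimethoxyphenyl)[(1S,2S,6S)-3-methyl-2-(3-methylbut-2-en-1-yl)-6-phenylcyclohex-3-en-1-yl]methanone | COc1cc(O)c(C(=O)[C@H]2[C@H](CC=C(C)C)C(C)=CC[C@@H]2c2ccccc2)c(O)c1OC | target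

## Step count and least certain steps

Total: 10 steps. Longest linear sequence: 10 steps (1 → 16); enone 8 is bought.

Step 5 (key step, proposed new method). Most likely to go wrong: loss of the primary amine by condensation with the formyl group of 7, which would stop turnover; self-condensation of 7 before it adds; and weaker face discrimination with a donor that has not been used in this catalysis. Migration of the C2=C3 double bond towards the aryl ketone under the amine salt is a lesser risk, because it only touches the re-equilibrating C1 centre.
Fallback with known chemistry, from 6, returning at 11: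
- Aldol condensation of 6 with benzaldehyde (KOH, EtOH) should give the chalcone (E)-1-[2,6-bis(methoxymethoxy)-3,4-dimethoxyphenyl]-3-phenylprop-2-en-1-one F1.
- Thermal [4+2] cycloaddition of F1 with (E)-1-methoxy-2-methyl-3-(trimethylsilyloxy)buta-1,3-diene (PhMe, 130 °C, sealed tube) should give the racemic cycloadduct [2,6-bis(methoxymethoxy)-3,4-dimethoxyphenyl][2-methoxy-3-methyl-6-phenyl-4-(trimethylsilyloxy)cyclohex-3-en-1-yl]methanone F2. The nucleophilic CH2 terminus of the diene bonds to the benzylic carbon, and aroyl and phenyl stay trans.
- Brief treatment with 0.1 M HCl in THF at 0 °C hydrolyses the silyl enol ether and eliminates methanol to the racemic trans-4-aroyl-2-methyl-5-phenylcyclohex-2-en-1-one F3.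
- Preparative chromatography on a chiral stationary phase separates F3 into 11 and its enantiomer.
This fallback avoids the formyl ketone and the amine altogether, at the cost of half the material.

Step 8 (with step 7). Most likely to go wrong: slow rearrangement, because the ring must flip to place the C4 oxygen pseudoaxial with the phenyl group syn-axial, so that loss of the allylic oxygen to a diene competes at the temperature needed.

Step 6. Most likely to go wrong: hydride delivery to the other face, if the half-chair with axial aroyl and phenyl reacts. This gives the C4 epimer, which would carry the side chain to the wrong face of C2. Reduction of the aryl ketone is less likely.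
Fallback from 11, returning at 12:
- The reduction then gives the epimer [2,6-bis(methoxymethoxy)-3,4-dimethoxyphenyl][(1S,4S,6S)-4-hydroxy-3-methyl-6-phenylcyclohex-2-en-1-yl]methanone F4.
- Mitsunobu inversion (4-nitrobenzoic acid, PPh3, diisopropyl azodicarboxylate, THF, 0 °C) gives (1R,4S,5S)-4-[2,6-bis(methoxymethoxy)-3,4-dimethoxybenzoyl]-2-methyl-5-phenylcyclohex-2-en-1-yl 4-nitrobenzoate F5.
- Methanolysis (K2CO3, MeOH) gives 12.

Step 3. Most likely to go wrong: proton transfer from the acetamide to the hindered aryllithium, which returns 4, and some lithiation at the other ring position flanked by two oxygens.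
Fallback from 4 (through 5), returning at 6:
- 5 is quenched with acetaldehyde at −78 °C, which reacts faster than it can be deprotonated, to give 1-[2,6-bis(methoxymethoxy)-3,4-dimethoxyphenyl]ethan-1-ol F6.
- Oxidation of the benzylic alcohol (MnO2, CH2Cl2, or 2-iodoxybenzoic acid, EtOAc, 70 °C) gives 6. Any regioisomer is removed at the alcohol stage.

## Further compounds

F1 | step 5 | (E)-1-[2,6-bis(methoxymethoxy)-3,4-dimethoxyphenyl]-3-phenylprop-2-en-1-one | COCOc1cc(OC)c(OC)c(OCOC)c1C(=O)/C=C/c1ccccc1
F2 | step 5 | racemic [2,6-bis(methoxymethoxy)-3,4-dimethoxyphenyl][2-methoxy-3-methyl-6-phenyl-4-(trimethylsilyloxy)cyclohex-3-en-1-yl]methanone (1,6-trans, epimers at C2; both enantiomers shown) | COCOc1cc(OC)c(OC)c(OCOC)c1C(=O)[C@H]1C(OC)C(C)=C(O[Si](C)(C)C)C[C@@H]1c1ccccc1.COCOc1cc(OC)c(OC)c(OCOC)c1C(=O)[C@@H]1C(OC)C(C)=C(O[Si](C)(C)C)C[C@H]1c1ccccc1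
F3 | step 5 | racemic trans-4-[2,6-bis(methoxymethoxy)-3,4-dimethoxybenzoyl]-2-methyl-5-phenylcyclohex-2-en-1-one (1:1 mixture of 11 and its enantiomer) | COCOc1cc(OC)c(OC)c(OCOC)c1C(=O)[C@H]1C=C(C)C(=O)C[C@@H]1c1ccccc1.COCOc1cc(OC)c(OC)c(OCOC)c1C(=O)[C@@H]1C=C(C)C(=O)C[C@H]1c1ccccc1
F4 | step 6 | [2,6-bis(methoxymethoxy)-3,4-dimethoxyphenyl][(1S,4S,6S)-4-hydroxy-3-methyl-6-phenylcyclohex-2-en-1-yl]methanone | COCOc1cc(OC)c(OC)c(OCOC)c1C(=O)[C@H]1C=C(C)[C@@H](O)C[C@@H]1c1ccccc1
F5 | step 6 | (1R,4S,5S)-4-[2,6-bis(methoxymethoxy)-3,4-dimethoxybenzoyl]-2-methyl-5-phenylcyclohex-2-en-1-yl 4-nitrobenzoate | COCOc1cc(OC)c(OC)c(OCOC)c1C(=O)[C@H]1C=C(C)[C@H](OC(=O)c2ccc(cc2)[N+](=O)[O-])C[C@@H]1c1ccccc1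
F6 | step 3 | 1-[2,6-bis(methoxymethoxy)-3,4-dimethoxyphenyl]ethan-1-ol (racemic) | COCOc1cc(OC)c(OC)c(OCOC)c1C(C)O
A1 | alternative 1 | (2S,3R,4S)-2-(3-methylbut-2-en-1-yl)-4-phenyl-3-[tris(methylsulfanyl)methyl]cyclohexan-1-one | CSC(SC)(SC)[C@H]1[C@H](CC=C(C)C)C(=O)CC[C@@H]1c1ccccc1
A2 | alternative 1 | (S)-4-phenylcyclohex-2-en-1-one | O=C1CC[C@H](c2ccccc2)C=C1
A3 | alternative 1 | tris(methylthio)methyllithium | [Li]C(SC)(SC)SC
A4 | alternative 1 | 1-bromo-3-methylbut-2-ene | CC(C)=CCBr
A5 | alternative 2 | 2-{[(tert-butyldimethylsilyl)oxy][(1S,2S,6S)-3-methyl-2-(3-methylbut-2-en-1-yl)-6-phenylcyclohex-3-en-1-yl]methyl}-4,5-dimethoxy-3-[(triisopropylsilyl)oxy]phenol (carbinol epimers) | COc1cc(O)c(C(O[Si](C)(C)C(C)(C)C)[C@H]2[C@H](CC=C(C)C)C(C)=CC[C@@H]2c2ccccc2)c(O[Si](C(C)C)(C(C)C)C(C)C)c1OC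
A6 | alternative 2 | 2,3-dimethoxycyclobut-2-en-1-one | COC1=C(OC)C(=O)C1
A7 | alternative 2 | tert-butyldimethyl{[1-[(1S,2S,6S)-3-methyl-2-(3-methylbut-2-en-1-yl)-6-phenylcyclohex-3-en-1-yl]-3-[(triisopropylsilyl)oxy]prop-2-yn-1-yl]oxy}silane (carbinol epimers) | CC(C)[Si](C(C)C)(C(C)C)OC#CC(O[Si](C)(C)C(C)(C)C)[C@H]1[C@H](CC=C(C)C)C(C)=CC[C@@H]1c1ccccc1
A8 | alternative 3 | (6-hydroxy-2,3,4-trimethoxyphenyl)[(1S,2S,6S)-3-methyl-2-(3-methylbut-2-en-1-yl)-6-phenylcyclohex-3-en-1-yl]methanone | COc1cc(O)c(C(=O)[C@H]2[C@H](CC=C(C)C)C(C)=CC[C@@H]2c2ccccc2)c(OC)c1OC
A9 | alternative 3 | (1S,2S,6S)-3-methyl-2-(3-methylbut-2-en-1-yl)-6-phenylcyclohex-3-ene-1-carboxylic acid | OC(=O)[C@H]1[C@H](CC=C(C)C)C(C)=CC[C@@H]1c1ccccc1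
A10 | alternative 3 | 3,4,5-trimethoxy-2-(trimethylsilyl)phenyl trifluoromethanesulfonate | COc1cc(OS(=O)(=O)C(F)(F)F)c([Si](C)(C)C)c(OC)c1OC
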